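The readings are calculated with constants of no real substance; the scatter is artificial.

**The impossibility.** A substrate turning straight into target is impossible in the birch run: at 50.0 min it had lost 39.0 %, far more than the 3 % of target read then, with a scatter of 1.5 percentage points. So I followed the substrate and left target aside.

in all of them: substrate 0.20 M

| charge | coupling partner | scavenger | remark | time |
|---|---|---|---|---|
| birch | 0.80 M | 0.080 M | run made earlier |  |
| flask | 0.800 M | 0.160 M |  | 3.0 h |

- birch (time / min: substrate / %, target / %): 10.0: 90, 2; 20.0: 81, 3; 25.0: 77, 0; 40.0: 66, 5; 50.0: 61, 3

(readings scatter by 1.5 percentage points)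

- the analysis behind the earlier runs scatters by 1.5 percentage points, standard deviation
- a reading or a percentage of target counts all its forms, free or not
- the earlier runs do not show how much of coupling partner is bound; that part of a forecast is a guess
- no earlier run changes the charge of scavenger; that part of a forecast is a guess

1. part of the substrate that has reacted at 3.0 h
2. share of free coupling partner in free coupling partner and idle adduct A together, at 3.0 h

**Main step.** I first took substrate plus coupling partner as one process, with partner held at its charge of 4.00 equivalents: a pseudo-first-order picture. The last birch reading then gives the substrate half-life at charged partner, 1.17 h, a reading that carries the scatter. Over the 3.0 h of the flask, that half-life puts the reacted part at 83.1 %.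

**Partner used.** Taken one to one, that turnover leaves 79.2 % of the partner, so 89.6 % midway through the turnover. Dividing by this stretches the half-life to 1.30 h and lowers my figure to 79.7 %, to which I committed.

**The rest.** No earlier run changes the scavenger, so going from 0.080 M to 0.160 M I guessed no change in the half-life. Bound partner was unseen, so I reckoned no free share.

**The forecast.** It gave 82 % reacted, above my figure, and a free share of 97 %, judging that “the scavenger seems to take up what forms, stoichiometrically, until exhausted”.

**The result.** The flask gave 77.6 % reacted and a free share of 90.5 %, under this scheme:

    substrate + coupling partner ⇌ intermediate (K = 43.0 M⁻¹, k = 2.21 × 10⁻⁴ M⁻¹ s⁻¹)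
    intermediate ⇌ target + released group (K = 1.40 M, k = 6.80 × 10⁻⁵ s⁻¹)
    coupling partner + released group ⇌ idle adduct A, settled at all times (K = 244 M⁻¹)
    scavenger + released group → scavenged by-product (k = 0.00296 M⁻¹ s⁻¹)
    coupling partner + target ⇌ idle adduct B, settled at all times (K = 14.0 M⁻¹)
    coupling partner + target → over-reaction product (k = 2.47 × 10⁻⁴ M⁻¹ s⁻¹)

At 3.00 h free coupling partner in the flask stood at 67 % of its charge, beside 0.0564 M of idle adduct A. Stretched to that partner, the half-life becomes 1.74 h and gives 69.7 %, below the result, while the charged half-life's 83.1 % lies above it. For a neighbour flask charged with 0.20 M of partner, its other charges and time as in the flask, the half-life becomes 4.67 h, and 8.53 h at its final 55 % free partner. These give reacted parts of 35.9 % and 21.6 %; that neighbour flask gave 29.9 %.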